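The synthesis rests on tracing the C3–C1' bond of the pyranone (C ring) back to the C2–C1' bond of a flavanone, which aldol condensation and oxa-Michael closure should deliver easily. One iodine(III) oxidation then shifts the B ring from C2 to C3 and creates the C2=C3 double bond. It exploits the para oxygen O4' of the B ring, which lets C1' bridge C2 and C3 as a phenonium ion, and ring oxygen O1, which stabilises the cation left at C2. The precursor is racemic 5,7,4'-tris(benzyloxy)-6-methoxyflavanone, whose methoxy group is locked at C6 because only one phenol was free to cyclise. Hydrogenolysis and dianion-directed 4'-O-prenylation finish the achiral target.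

Key step: step 6

Remark: the target SMILES contains no stereocentre and no stereogenic double bond, so the "single enantiomer" is the achiral compound itself and nothing has to be set or resolved.

Step 1
Reactants: 1 2',4',6'-trihydroxyacetophenone (phloroacetophenone)
Product: 2 4',6'-bis(benzyloxy)-2'-hydroxyacetophenone
Conditions: BnBr (2.05 equiv), K2CO3 (2.2 equiv), DMF, rt to 50 °C
Reagents that add atoms: benzyl bromide, BrCc1ccccc1
Why: Williamson etherification in which the 4'-OH and then one of the two equivalent ortho hydroxyls react, while the last ortho hydroxyl is held by a strong hydrogen bond to the acetyl carbonyl and stays free when the bromide is limited to two equivalents, the dipolar aprotic solvent favouring O- over C-benzylation.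

Step 2
Reactants: 2 4',6'-bis(benzyloxy)-2'-hydroxyacetophenone
Product: 4 4',6'-bis(benzyloxy)-2',5'-dihydroxyacetophenone, via potassium aryl 5'-sulfate 3 (not isolated)
Conditions: K2S2O8 (1.1 equiv, added slowly), aq KOH, pyridine, 10–20 °C, 24 h; HCl to pH 4, unreacted 2 extracted and recycled; aqueous phase 2 M HCl, 70 °C, N2
Reagents that add atoms: potassium persulfate, [K+].[K+].[O-]S(=O)(=O)OOS(=O)(=O)[O-]
Why: Elbs persulfate oxidation, in which the phenoxide attacks the peroxide oxygen through its only open para carbon C5', so the new oxygen lands between the two benzyloxy groups as a sulfate ester that shields it from over-oxidation until mild acid hydrolysis, and the benzyl ethers and the ketone tolerate both stages.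

Step 3
Reactants: 4 4',6'-bis(benzyloxy)-2',5'-dihydroxyacetophenone
Product: 5 4',6'-bis(benzyloxy)-2'-hydroxy-5'-methoxyacetophenone
Conditions: MeI (1.05 equiv), K2CO3 (1.1 equiv), acetone, reflux, N2
Reagents that add atoms: methyl iodide, CI
Why: Chemoselective Williamson O-methylation, since the 5'-phenoxide is neither chelated nor conjugated with the acetyl group and is therefore much more nucleophilic than the hydrogen-bonded 2'-OH, so one equivalent of methyl iodide should stop at the monoether.

Step 4
Reactants: 5 4',6'-bis(benzyloxy)-2'-hydroxy-5'-methoxyacetophenone; 6 4-(benzyloxy)benzaldehyde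
Product: 7 (E)-4,4',6'-tris(benzyloxy)-2'-hydroxy-5'-methoxychalcone
Conditions: KOH (50% aq, 10 equiv), EtOH–THF, rt, 48 h, N2; cold 1 M HCl
Reagents that add atoms: none
Why: Claisen–Schmidt aldol condensation of the methyl ketone enolate with a non-enolisable aldehyde followed by E1cB dehydration to the conjugated E-enone, with all ethers inert to hydroxide and any flavanone already formed converging in step 5.

Step 5
Reactants: 7 (E)-4,4',6'-tris(benzyloxy)-2'-hydroxy-5'-methoxychalcone
Product: 8 racemic 5,7,4'-tris(benzyloxy)-6-methoxyflavanone
Conditions: NaOAc (5 equiv), EtOH–1,4-dioxane (3:1), reflux, 24–48 h; recovered 7 resubmitted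
Reagents that add atoms: none
Why: Reversible intramolecular oxa-Michael addition (6-endo-trig) of the only free phenol onto the enone, with the equilibrium tilted to the flavanone because the 6'-benzyloxy group twists the chalcone carbonyl out of conjugation; C2 forms racemic, which is harmless because step 6 erases it.

Step 6
Reactants: 8 racemic 5,7,4'-tris(benzyloxy)-6-methoxyflavanone
Product: 10 5,7,4'-tris(benzyloxy)-6-methoxyisoflavone (tectorigenin tribenzyl ether), via trans-3-iodanylflavanone 9 (not isolated)
Conditions: PhI(OH)OTs (HTIB, 1.2 equiv), dry MeCN, reflux, N2; aq NaHCO3 work-up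
Reagents that add atoms: none
Why: Acid-catalysed enolisation lets C3 attack iodine(III) on the face opposite the 2-aryl group to give trans-3-iodanylflavanone 9; in its diaxial half-chair the 4-benzyloxyphenyl ring lies antiperiplanar to the C3–I bond, bridges C2 and C3 as a phenonium ion while iodobenzene departs, and opens towards C3 because the cation left at C2 is an O1-stabilised oxocarbenium ion, which loses H-3 to give the chromone. The closest known reaction type is the iodine(III)- or thallium(III)-mediated oxidative 2,3-aryl migration of 4'-alkoxyflavanones to isoflavones, the laboratory counterpart of isoflavone synthase. No ring is closed: C3–C1' forms as C2–C1' breaks, the only cyclic event is the transient three-membered phenonium bridge (Ar1-3 participation), and the pyranone ring is retained. No stereocentre survives, since the C2 centre of 8 and the substrate-controlled trans C3 centre of 9 are both erased. The step needs B-ring migration to beat A-ring migration (ring contraction to a dihydrobenzofuran-3-carboxylate) and plain dehydrogenation to the flavone: the para-benzyloxy donor raises the migratory aptitude of the B ring, and dry acetonitrile, unlike orthoformate or methanol, leaves C4 as an sp2 carbonyl, so the A ring has no tetrahedral C4 to migrate from and no external nucleophile attacks C3. All phenols are masked as benzyl ethers and no alkene is present, so the oxidant has no easier target.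

Step 7
Reactants: 10 5,7,4'-tris(benzyloxy)-6-methoxyisoflavone
Product: 11 tectorigenin (5,7,4'-trihydroxy-6-methoxyisoflavone)
Conditions: H2 (1 atm), 10% Pd/C, THF–MeOH, rt, stopped at 3 equiv H2 uptake (10 recrystallised first to remove iodobenzene traces)
Reagents that add atoms: none
Why: Catalytic hydrogenolysis of the three aryl benzyl ethers, which in neutral solvent at 1 atm should outrun saturation of the chromone C2=C3 bond if stopped at the calculated uptake, leaves the aryl methyl ether untouched and also converges any material that lost its 5-O-benzyl group in step 6.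

Step 8
Reactants: 11 tectorigenin; 12 prenyl bromide (1-bromo-3-methylbut-2-ene)
Product: 14 5,7-dihydroxy-6-methoxy-4'-(3-methylbut-2-enyloxy)isoflavone, via dipotassium 7,4'-diphenoxide 13 (not isolated)
Conditions: KOtBu (2.05 equiv), dry DMF, 0 °C, 20 min; 12 (1.0 equiv) in DMF added over 1 h, 0 °C; KH2PO4 buffer (pH 6–7); work-up below 30 °C
Reagents that add atoms: none
Why: Regioselective Williamson O-alkylation of a polyphenolate, in which two equivalents of base ionise 7-OH and 4'-OH but not the chelated 5-OH, and in dianion 13 the localised 4'-phenoxide is far more nucleophilic than the 7-phenoxide (a vinylogous carboxylate flanked by 6-OMe), so the limiting allylic bromide should be taken at O4' by SN2, while the cold, aprotic, non-acidic regime avoids Claisen rearrangement, prenyl ether cleavage and pyranone opening.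

Compound list
1 | 2',4',6'-trihydroxyacetophenone (phloroacetophenone) | CC(=O)c1c(O)cc(O)cc1O | starting material
2 | 4',6'-bis(benzyloxy)-2'-hydroxyacetophenone | CC(=O)c1c(O)cc(OCc2ccccc2)cc1OCc1ccccc1 | intermediate
3 | potassium 3-acetyl-2,6-bis(benzyloxy)-4-hydroxyphenyl sulfate (not isolated) | CC(=O)c1c(O)cc(OCc2ccccc2)c(OS(=O)(=O)[O-])c1OCc1ccccc1.[K+] | intermediate
4 | 4',6'-bis(benzyloxy)-2',5'-dihydroxyacetophenone | CC(=O)c1c(O)cc(OCc2ccccc2)c(O)c1OCc1ccccc1 | intermediate
5 | 4',6'-bis(benzyloxy)-2'-hydroxy-5'-methoxyacetophenone | CC(=O)c1c(O)cc(OCc2ccccc2)c(OC)c1OCc1ccccc1 | intermediate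
6 | 4-(benzyloxy)benzaldehyde | O=Cc1ccc(OCc2ccccc2)cc1 | starting material
7 | (E)-4,4',6'-tris(benzyloxy)-2'-hydroxy-5'-methoxychalcone | O=C(/C=C/c1ccc(OCc2ccccc2)cc1)c1c(O)cc(OCc2ccccc2)c(OC)c1OCc1ccccc1 | intermediate
8 | 5,7,4'-tris(benzyloxy)-6-methoxyflavanone (racemic at C2) | O=C1CC(c2ccc(OCc3ccccc3)cc2)Oc2cc(OCc3ccccc3)c(OC)c(OCc3ccccc3)c21 | intermediate
9 | trans-5,7,4'-tris(benzyloxy)-6-methoxy-3-[phenyl(tosyloxy)-lambda3-iodanyl]flavanone (racemic, relative configuration drawn, not isolated) | O=C1[C@H](I(c2ccccc2)OS(=O)(=O)c2ccc(C)cc2)[C@@H](c2ccc(OCc3ccccc3)cc2)Oc2cc(OCc3ccccc3)c(OC)c(OCc3ccccc3)c21 | intermediate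
10 | 5,7,4'-tris(benzyloxy)-6-methoxyisoflavone | O=c1c(-c2ccc(OCc3ccccc3)cc2)coc2cc(OCc3ccccc3)c(OC)c(OCc3ccccc3)c12 | intermediate
11 | tectorigenin (5,7,4'-trihydroxy-6-methoxyisoflavone) | COc1c(O)cc2occ(-c3ccc(O)cc3)c(=O)c2c1O | intermediate
12 | prenyl bromide (1-bromo-3-methylbut-2-ene) | CC(C)=CCBr | starting material
13 | dipotassium 7,4'-diphenoxide of tectorigenin (not isolated) | COc1c([O-])cc2occ(-c3ccc([O-])cc3)c(=O)c2c1O.[K+].[K+] | intermediate
14 | 5,7-dihydroxy-6-methoxy-4'-(3-methylbut-2-enyloxy)isoflavone | COc1c(O)cc2occ(-c3ccc(OCC=C(C)C)cc3)c(=O)c2c1O | target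

Total step count: 8. Longest linear sequence: 8 steps (1 to 14); 6 and 12 are bought.

Steps most likely to fail

Step 6. The iodanyl intermediate may be diverted into simple dehydrogenation. Iodine(III) may attack the electron-rich A ring at C8. The sulfonic acid released may strip the peri 5-O-benzyl group before oxidation and slow enolisation. The fallback sets out from chalcone 7 and returns at isoflavone 10, performing the aryl shift on the open-chain enone instead of the flavanone. Thallium(III) nitrate trihydrate in methanol–trimethyl orthoformate at rt should give, by oxidative 1,2-aryl migration (favoured by the donor B ring), racemic 1-[4,6-bis(benzyloxy)-2-hydroxy-5-methoxyphenyl]-2-[4-(benzyloxy)phenyl]-3,3-dimethoxypropan-1-one F1. Warming this with catalytic HCl in methanol–THF should close the 2'-phenol onto the unmasked aldehyde carbon, with loss of methanol, to give 10.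

Step 2. Conversion may stay low because the lipophilic phenoxide dissolves poorly and C5' is crowded by two benzyloxy groups. The liberated hydroquinone may also be over-oxidised by air during work-up. The fallback sets out from 2 and returns at 4 by a quinone detour. Teuber oxidation with potassium nitrosodisulfonate (phosphate-buffered water–acetone, or CH2Cl2 with a phase-transfer salt) should give 2-acetyl-3,5-bis(benzyloxy)-1,4-benzoquinone F2. Reduction with aqueous sodium dithionite in a two-phase ethyl acetate system then gives hydroquinone 4.

Step 8. Discrimination between the 4'- and 7-phenoxides may be incomplete, and double alkylation or C-prenylation at C8 may compete. The fallback sets out from 11 and returns at 14 by temporarily blocking O7.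
- The monoanion (K2CO3, 1.0 equiv, DMF, rt), which carries its charge on the most acidic 7-OH, is alkylated with allyl bromide (1.0 equiv) to 7-O-allyltectorigenin F3.
- K2CO3 and 12 in acetone then alkylate the only remaining non-chelated phenol to the 7-O-allyl derivative of the target, F4.
- Pd(PPh3)4 (cat.) with morpholine in THF at rt removes the unsubstituted allyl group, which ionises much faster than the trisubstituted prenyl ether and departs from the better leaving 7-aryloxide, to give 14.

Further compounds
F1 | step 6 | 1-[4,6-bis(benzyloxy)-2-hydroxy-5-methoxyphenyl]-2-[4-(benzyloxy)phenyl]-3,3-dimethoxypropan-1-one (racemic) | COC(OC)C(c1ccc(OCc2ccccc2)cc1)C(=O)c1c(O)cc(OCc2ccccc2)c(OC)c1OCc1ccccc1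
F2 | step 2 | 2-acetyl-3,5-bis(benzyloxy)-1,4-benzoquinone | CC(=O)C1=C(OCc2ccccc2)C(=O)C(OCc2ccccc2)=CC1=O
F3 | step 8 | 7-O-allyltectorigenin | C=CCOc1cc2occ(-c3ccc(O)cc3)c(=O)c2c(O)c1OC
F4 | step 8 | 7-O-allyl derivative of the target | C=CCOc1cc2occ(-c3ccc(OCC=C(C)C)cc3)c(=O)c2c(O)c1OC
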